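The lactone is traced back to an acyclic core by cutting both aryl–carbon bonds: C7–aryl (benzyl CH2 on lactone C3) and C7′–aryl (carbinol carbon on C4). Since both rings are the same 4-hydroxy-3-methoxyphenyl group, one O-silylated aryl Grignard reagent serves twice in one flask (step 10): it adds to a Weinreb amide (C7′) and, with copper catalysis, opens a 2,2-disubstituted glycidic tert-butyl ester at its CH2 (C7), unveiling the C3 tertiary alcohol. The precursor is a six-carbon epoxy ester that already holds both ring stereocentres, the Weinreb amide and the silylated C5–O arm; a catalytic asymmetric keto ester aldol sets its two stereocentres.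

Key step: step 10

Atom labels: oxolan-2-one O1, C2 (C=O), C3 (benzyl-bearing carbinol), C4, C5; C7 is the benzylic CH2 on C3 and C7′ the exocyclic carbinol carbon on C4.
Remark on the chemistry: the (2R)-oxirane/(2S)-side-chain geometry of 12 is the (3S,4R) geometry of the target; descriptor changes along the route come only from CIP priority changes, never from inversion.
Assumption: bromopyruvic acid is used in its anhydrous keto form.

Step 1
Reactants: 1 4-bromo-2-methoxyphenol
Product: 2 tert-butyl(4-bromo-2-methoxyphenoxy)dimethylsilane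
Conditions: TBSCl, imidazole, DMF, rt
Reagents that add atoms: tert-butyldimethylsilyl chloride, CC(C)(C)[Si](C)(C)Cl
Why: Imidazole-promoted O-silylation of a phenol is routine and leaves the aryl bromide untouched.

Step 2
Reactants: 3 bromopyruvic acid
Product: 4 tert-butyl 3-bromo-2-oxopropanoate
Conditions: tBuOC(=NH)CCl3, CH2Cl2–cyclohexane, rt
Reagents that add atoms: tert-butyl 2,2,2-trichloroacetimidate, CC(C)(C)OC(=N)C(Cl)(Cl)Cl
Why: Trichloroacetimidate esterification transfers the tert-butyl group to the acid without base, so the base-sensitive α-bromo ketone should survive.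

Step 3
Reactants: 5 methyl 3-hydroxypropanoate
Product: 6 methyl 3-[(tert-butyldimethylsilyl)oxy]propanoate
Conditions: TBSCl, imidazole, CH2Cl2, 0 °C to rt
Reagents that add atoms: tert-butyldimethylsilyl chloride, CC(C)(C)[Si](C)(C)Cl
Why: Standard silyl ether formation on a primary alcohol.

Step 4
Reactants: 6 methyl 3-[(tert-butyldimethylsilyl)oxy]propanoate
Product: 7 S-ethyl 3-[(tert-butyldimethylsilyl)oxy]propanethioate
Conditions: Me3Al, EtSH, CH2Cl2, 0 °C to rt
Reagents that add atoms: ethanethiol, CCS
Why: The dimethylaluminium thiolate formed in situ exchanges the methyl ester for the thioester (aluminium-mediated ester-to-thioester exchange) without touching the silyl ether.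

Step 5
Reactants: 7 S-ethyl 3-[(tert-butyldimethylsilyl)oxy]propanethioate
Product: 8 (Z)-tert-butyl{[3-(ethylsulfanyl)-3-(trimethylsilyloxy)prop-2-en-1-yl]oxy}dimethylsilane (silyl ketene thioacetal, Z expected as the main isomer)
Conditions: LDA (commercial solution), TMSCl, THF, −78 °C
Reagents that add atoms: chlorotrimethylsilane, C[Si](C)(C)Cl
Why: Kinetic enolisation with in situ O-silylation (silyl ketene acetal formation) should outpace β-loss of silyloxide at −78 °C; the geometry is not critical because both isomers are expected to converge in step 6.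

Step 6
Reactants: 4 tert-butyl 3-bromo-2-oxopropanoate; 8 silyl ketene thioacetal
Product: 10 tert-butyl (2S,3S)-2-(bromomethyl)-3-{[(tert-butyldimethylsilyl)oxy]methyl}-4-(ethylsulfanyl)-2-hydroxy-4-oxobutanoate, via trimethylsilyl ether 9 (not isolated)
Conditions: Cu(OTf)2/(S,S)-tBu-bis(oxazoline) (10 mol%), THF, −78 °C; then citric acid, MeOH, 0 °C
Reagents that add atoms: none
Why: In this copper(II)–bis(oxazoline)-catalysed Mukaiyama aldol to an α-keto ester, two-point binding of 4 through ketone and ester carbonyls to the chiral copper centre should expose one ketone face and set C2 (S), the open transition state should give the syn adduct and so C3 (S) from either enolsilane geometry, and mild acid then cleaves only the O–SiMe3 bond.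

Step 7
Reactants: 10 thioester bromohydrin
Product: 11 tert-butyl (2S,3S)-2-(bromomethyl)-3-{[(tert-butyldimethylsilyl)oxy]methyl}-2-hydroxy-4-[methoxy(methyl)amino]-4-oxobutanoate
Conditions: Me3Al, MeNHOMe·HCl, CH2Cl2, 0 °C to rt
Reagents that add atoms: N,O-dimethylhydroxylamine hydrochloride, CNOC.Cl
Why: Aluminium amide aminolysis of the thioester (Weinreb amide synthesis), helped by the neighbouring aluminium alkoxide, should leave the hindered tert-butyl ester and both stereocentres untouched.

Step 8
Reactants: 11 Weinreb amide bromohydrin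
Product: 12 tert-butyl (2R)-2-{(2S)-3-[(tert-butyldimethylsilyl)oxy]-1-[methoxy(methyl)amino]-1-oxopropan-2-yl}oxirane-2-carboxylate
Conditions: K2CO3, MeOH, 0 °C
Reagents that add atoms: none
Why: Intramolecular Williamson closure (3-exo-tet) of the bromohydrin does not break the carbinol C–O bond, so the quaternary centre keeps its geometry, and carbonate is too weak to deprotonate the amide α-carbon.

Step 9
Reactants: 2 tert-butyl(4-bromo-2-methoxyphenoxy)dimethylsilane
Product: 13 {4-[(tert-butyldimethylsilyl)oxy]-3-methoxyphenyl}magnesium bromide (titrated THF solution)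
Conditions: Mg, I2 (cat.), THF, 40 °C
Reagents that add atoms: magnesium, [Mg]
Why: Magnesium insertion into the aryl–bromine bond (Grignard formation) is compatible with aryl silyl ethers.

Step 10
Reactants: 12 epoxy Weinreb amide tert-butyl ester; 13 aryl Grignard reagent (two equivalents enter the product)
Product: 15 tert-butyl (2S,3S)-2-hydroxy-2-{[4-(tert-butyldimethylsilyloxy)-3-methoxyphenyl]methyl}-3-{[(tert-butyldimethylsilyl)oxy]methyl}-4-[4-(tert-butyldimethylsilyloxy)-3-methoxyphenyl]-4-oxobutanoate, via magnesium hemiaminal chelate 14 (not isolated)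
Conditions: 13 (2.6 equiv), THF, −20 to 0 °C; then CuI (15 mol%), −30 to 0 °C; aq. NH4Cl, −20 °C
Reagents that add atoms: none
Why: The Grignard reagent first adds to the N-methoxy-N-methylamide to give the five-membered magnesium chelate 14, which does not collapse to a ketone before work-up, so over-addition is excluded and the adjacent CH is no longer acidic. Copper(I) iodide then turns the remaining Grignard reagent into an arylcopper species that opens the oxirane by SN2 attack at its unsubstituted CH2, forming the C7–aryl bond and the tertiary magnesium alkoxide. The closest known reactions are the Weinreb ketone synthesis and the copper-catalysed Grignard opening of 2-substituted glycidic esters at C3, here run one after the other in one flask. No ring is closed and no stereocentre is created: the quaternary C–O bond is never broken, so the future C3 is retained, and the neighbouring CH centre is not enolised. The step needs chemoselectivity only, which the chelate (one aryl per amide), copper together with the steric bias of the 2,2-disubstituted oxirane (CH2 attack) and the shielding tert-butyl group of the ester should secure.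

Step 11
Reactants: 15 diaryl β-hydroxy ketone tert-butyl ester
Product: 17 (3S,4S)-3-hydroxy-3-{[4-(tert-butyldimethylsilyloxy)-3-methoxyphenyl]methyl}-4-[4-(tert-butyldimethylsilyloxy)-3-methoxybenzoyl]oxolan-2-one, via dihydroxy acid 16 (not isolated)
Conditions: TFA–CH2Cl2 (1:4), H2O (5 equiv), 0 °C to rt
Reagents that add atoms: none
Why: Acidolysis of the tert-butyl ester and of the primary alkyl silyl ether should release a γ-hydroxy acid that lactonises at once (5-exo-trig acyl substitution), while the phenolic silyl ethers resist acid and the aroyl group already sits trans to the benzyl group, the more stable arrangement at C4.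

Step 12
Reactants: 17 keto lactone
Product: 18 (3S,4R)-3-hydroxy-4-{(R)-hydroxy[4-(tert-butyldimethylsilyloxy)-3-methoxyphenyl]methyl}-3-{[4-(tert-butyldimethylsilyloxy)-3-methoxyphenyl]methyl}oxolan-2-one
Conditions: Zn(BH4)2 (ethereal stock solution), Et2O–CH2Cl2, −40 to −10 °C; aq. NH4Cl
Reagents that add atoms: none
Why: In this chelation-controlled ketone reduction, zinc should bridge the C3 hydroxyl and the ketone oxygen in a six-membered chelate cis-fused to the lactone, and hydride should add to its exposed convex face to give the (R)-carbinol, the lactone being inert at this temperature.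

Step 13
Reactants: 18 bis-silyl ether
Product: 19 (3S,4R)-3-hydroxy-4-[(R)-hydroxy(4-hydroxy-3-methoxyphenyl)methyl]-3-[(4-hydroxy-3-methoxyphenyl)methyl]oxolan-2-one (CNP0352022.1)
Conditions: TBAF, AcOH, THF, 0 °C to rt
Reagents that add atoms: none
Why: Fluoride cleaves both aryl silyl ethers, and the acetic acid buffer keeps phenoxide and alkoxide levels low, so translactonisation onto the C7′ oxygen and quinone methide formation should not occur.

Compound list
1 | 4-bromo-2-methoxyphenol | COc1cc(Br)ccc1O | starting material
2 | tert-butyl(4-bromo-2-methoxyphenoxy)dimethylsilane | COc1cc(Br)ccc1O[Si](C)(C)C(C)(C)C | intermediate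
3 | bromopyruvic acid | O=C(O)C(=O)CBr | starting material
4 | tert-butyl 3-bromo-2-oxopropanoate | CC(C)(C)OC(=O)C(=O)CBr | intermediate
5 | methyl 3-hydroxypropanoate | COC(=O)CCO | starting material
6 | methyl 3-[(tert-butyldimethylsilyl)oxy]propanoate | COC(=O)CCO[Si](C)(C)C(C)(C)C | intermediate
7 | S-ethyl 3-[(tert-butyldimethylsilyl)oxy]propanethioate | CCSC(=O)CCO[Si](C)(C)C(C)(C)C | intermediate
8 | (Z)-tert-butyl{[3-(ethylsulfanyl)-3-(trimethylsilyloxy)prop-2-en-1-yl]oxy}dimethylsilane | CCS/C(O[Si](C)(C)C)=C\CO[Si](C)(C)C(C)(C)C | intermediate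
9 | tert-butyl (2S,3S)-2-(bromomethyl)-3-{[(tert-butyldimethylsilyl)oxy]methyl}-4-(ethylsulfanyl)-4-oxo-2-(trimethylsilyloxy)butanoate | BrC[C@@](O[Si](C)(C)C)(C(=O)OC(C)(C)C)[C@H](CO[Si](C)(C)C(C)(C)C)C(=O)SCC | intermediate (not isolated)
10 | tert-butyl (2S,3S)-2-(bromomethyl)-3-{[(tert-butyldimethylsilyl)oxy]methyl}-4-(ethylsulfanyl)-2-hydroxy-4-oxobutanoate | BrC[C@@](O)(C(=O)OC(C)(C)C)[C@H](CO[Si](C)(C)C(C)(C)C)C(=O)SCC | intermediate
11 | tert-butyl (2S,3S)-2-(bromomethyl)-3-{[(tert-butyldimethylsilyl)oxy]methyl}-2-hydroxy-4-[methoxy(methyl)amino]-4-oxobutanoate | BrC[C@@](O)(C(=O)OC(C)(C)C)[C@H](CO[Si](C)(C)C(C)(C)C)C(=O)N(C)OC | intermediate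
12 | tert-butyl (2R)-2-{(2S)-3-[(tert-butyldimethylsilyl)oxy]-1-[methoxy(methyl)amino]-1-oxopropan-2-yl}oxirane-2-carboxylate | CC(C)(C)OC(=O)[C@]1(CO1)[C@H](CO[Si](C)(C)C(C)(C)C)C(=O)N(C)OC | intermediate
13 | {4-[(tert-butyldimethylsilyl)oxy]-3-methoxyphenyl}magnesium bromide | COc1cc([Mg]Br)ccc1O[Si](C)(C)C(C)(C)C | intermediate
14 | bromomagnesium hemiaminal chelate of 12 after the first aryl addition, oxirane intact (hemiaminal carbon configuration undefined and transient) | CC(C)(C)OC(=O)[C@]1(CO1)[C@H](CO[Si](C)(C)C(C)(C)C)C(O[Mg]Br)(N(C)OC)c1ccc(O[Si](C)(C)C(C)(C)C)c(OC)c1 | intermediate (not isolated)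
15 | tert-butyl (2S,3S)-2-hydroxy-2-{[4-(tert-butyldimethylsilyloxy)-3-methoxyphenyl]methyl}-3-{[(tert-butyldimethylsilyl)oxy]methyl}-4-[4-(tert-butyldimethylsilyloxy)-3-methoxyphenyl]-4-oxobutanoate | COc1cc(C[C@@](O)(C(=O)OC(C)(C)C)[C@H](CO[Si](C)(C)C(C)(C)C)C(=O)c2ccc(O[Si](C)(C)C(C)(C)C)c(OC)c2)ccc1O[Si](C)(C)C(C)(C)C | intermediate
16 | (2S,3S)-2-hydroxy-3-(hydroxymethyl)-2-{[4-(tert-butyldimethylsilyloxy)-3-methoxyphenyl]methyl}-4-[4-(tert-butyldimethylsilyloxy)-3-methoxyphenyl]-4-oxobutanoic acid | COc1cc(C[C@@](O)(C(=O)O)[C@H](CO)C(=O)c2ccc(O[Si](C)(C)C(C)(C)C)c(OC)c2)ccc1O[Si](C)(C)C(C)(C)C | intermediate (not isolated)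
17 | (3S,4S)-3-hydroxy-3-{[4-(tert-butyldimethylsilyloxy)-3-methoxyphenyl]methyl}-4-[4-(tert-butyldimethylsilyloxy)-3-methoxybenzoyl]oxolan-2-one | COc1cc(C[C@@]2(O)C(=O)OC[C@@H]2C(=O)c2ccc(O[Si](C)(C)C(C)(C)C)c(OC)c2)ccc1O[Si](C)(C)C(C)(C)C | intermediate
18 | (3S,4R)-3-hydroxy-4-{(R)-hydroxy[4-(tert-butyldimethylsilyloxy)-3-methoxyphenyl]methyl}-3-{[4-(tert-butyldimethylsilyloxy)-3-methoxyphenyl]methyl}oxolan-2-one | COc1cc(C[C@@]2(O)C(=O)OC[C@@H]2[C@@H](O)c2ccc(O[Si](C)(C)C(C)(C)C)c(OC)c2)ccc1O[Si](C)(C)C(C)(C)C | intermediate
19 | (3S,4R)-3-hydroxy-4-[(R)-hydroxy(4-hydroxy-3-methoxyphenyl)methyl]-3-[(4-hydroxy-3-methoxyphenyl)methyl]oxolan-2-one | COc1cc(C[C@@]2(O)C(=O)OC[C@@H]2[C@@H](O)c2ccc(O)c(OC)c2)ccc1O | target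

Total step count: 13. Longest linear sequence: 10 steps (steps 3, 4, 5, 6, 7, 8, 10, 11, 12, 13, from 5 to 19).

Steps most likely to fail

Step 10. The sequence may stall after the first arylation, or the oxirane may be diverted before copper acts, either through opening by bromide from the magnesium salts or through base-induced opening from the amide α-position. The fallback separates the two arylations into discrete known reactions with isolation. Setting out from 12, a stoichiometric arylcopper reagent prepared from 13 and CuBr·SMe2 (THF, −40 °C) would open only the oxirane, since organocopper reagents do not add to amides, and give the ring-opened hydroxy Weinreb amide F1. Treating F1 with excess 13 (THF, 0 °C; the first equivalent forms the alkoxide) would then return to the route at 15.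

Step 6. Uncatalysed addition to the very electrophilic bromo keto ester may erode catalyst control over the ketone face, and the syn preference may drop with these bulkier partners. The fallback replaces catalyst control by a stoichiometric auxiliary. Setting out from 6, saponification (LiOH, THF–H2O) would give 3-[(tert-butyldimethylsilyl)oxy]propanoic acid F2. Coupling with 4-benzyl-1,3-thiazolidine-2-thione (EDC, DMAP; auxiliary as a single enantiomer, chosen for 3S in F4) would give the N-acyl thiazolidinethione F3. Its chlorotitanium enolate (TiCl4, i-Pr2NEt, NMP, CH2Cl2, −78 °C) would be added to 4 to give the imide bromohydrin F4. The auxiliary fixes the centre next to the imide; the configuration at the carbinol carbon depends on which ketone substituent sits pseudo-equatorial in the closed transition state, so F4 would be separated from its carbinol epimer at this stage. Displacement of the auxiliary (MeNHOMe·HCl, imidazole, CH2Cl2, rt) would return to the route at 11.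

Step 12. Facial selectivity may be insufficient if zinc binds the α-hydroxy lactone instead of bridging the hydroxyl and the ketone. The fallback replaces substrate control by catalyst control: setting out from 17, a Corey–Bakshi–Shibata reduction (oxazaborolidine catalyst, catecholborane, toluene, −60 °C, with one extra equivalent of borane for the tertiary hydroxyl) would lead directly to 18. The (S)-catalyst would be chosen if the aryl group behaves as the larger ketone substituent. No new compound is made.

Further compounds
F1 | step 10 | tert-butyl (2S,3S)-2-hydroxy-2-{[4-(tert-butyldimethylsilyloxy)-3-methoxyphenyl]methyl}-3-{[(tert-butyldimethylsilyl)oxy]methyl}-4-[methoxy(methyl)amino]-4-oxobutanoate | COc1cc(C[C@@](O)(C(=O)OC(C)(C)C)[C@H](CO[Si](C)(C)C(C)(C)C)C(=O)N(C)OC)ccc1O[Si](C)(C)C(C)(C)C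
F2 | step 6 | 3-[(tert-butyldimethylsilyl)oxy]propanoic acid | OC(=O)CCO[Si](C)(C)C(C)(C)C
F3 | step 6 | 4-benzyl-3-{3-[(tert-butyldimethylsilyl)oxy]propanoyl}-1,3-thiazolidine-2-thione (auxiliary stereochemistry not shown here or in F4) | S=C1N(C(=O)CCO[Si](C)(C)C(C)(C)C)C(Cc2ccccc2)CS1
F4 | step 6 | tert-butyl (2S,3S)-4-(4-benzyl-2-sulfanylidene-1,3-thiazolidin-3-yl)-2-(bromomethyl)-3-{[(tert-butyldimethylsilyl)oxy]methyl}-2-hydroxy-4-oxobutanoate | BrC[C@@](O)(C(=O)OC(C)(C)C)[C@H](CO[Si](C)(C)C(C)(C)C)C(=O)N1C(=S)SCC1Cc1ccccc1
F0 | step 12 | none | none
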